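**Strategy.** The route rests on the C1–C2 bond of the cyclohex-4-ene ring (C1/C3 = carboxamide-bearing carbons, C2 = heptenyl carbon, C6 = pentyl carbon). Because the C1 and C3 carbonyls are cis-1,3, they can share one isobutylamine nitrogen as an imide. C2 is then β to the C3 carbonyl and bonded to the α-carbon C1: a Michael bond. The precursor is an eight-membered cyclic imide, made by ring-closing metathesis, that carries an exocyclic (E)-octenylidene group at C3. One transannular Michael addition forms C1–C2, closes the cyclohexene and glutarimide rings together and sets C1, C2 and C3. Aminolysis of the imide then releases both amides.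

Key step: step 9

Remark on the chemistry: locants C1–C6 refer to the cyclohex-4-ene ring of the target as defined above; compounds 1, 3, 6, 8 and 9 are taken as commercial, and the triene intermediates 13–18 are handled at or below 40 °C because their cis-hexatriene units can dimerise or electrocyclise on heating.

Step 1
Reactants: 1 (3E)-non-3-en-2-one
Product: 2 (2S,3E)-non-3-en-2-ol
Conditions: (R)-2-methyl-CBS-oxazaborolidine (C18H20BNO, 0.1 equiv), BH3·SMe2 (0.6 equiv), THF, −30 °C; MeOH
Reagents that add atoms: none
Why: Corey–Bakshi–Shibata reduction: the (R)-oxazaborolidine–borane complex binds the carbonyl anti to the alkenyl (large) group and delivers hydride in a 1,2-sense to one face, which should set the carbinol centre as S.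

Step 2
Reactants: 2 (2S,3E)-non-3-en-2-ol; 3 triethyl orthoacetate
Product: 5 ethyl (3S,4E)-3-pentylhex-4-enoate, via mixed ketene acetal 4 (not isolated)
Conditions: 3 (5 equiv), EtCO2H (cat.), 135 °C, EtOH distilled off
Reagents that add atoms: none
Why: Johnson–Claisen rearrangement: the ketene acetal 4 formed by acid-catalysed exchange rearranges through a chair transition state with the methyl group equatorial, so the carbinol chirality is transferred suprafacially to the new pentyl-bearing centre (3S, the future ring C6) and the new propenyl alkene is E.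

Step 3
Reactants: 5 ethyl (3S,4E)-3-pentylhex-4-enoate; 6 2-methylpropan-1-amine (isobutylamine)
Product: 7 (3S,4E)-N-(2-methylpropyl)-3-pentylhex-4-enamide
Conditions: 6 (5 equiv), 1,5,7-triazabicyclo[4.4.0]dec-5-ene (0.3 equiv), 75 °C, sealed tube
Reagents that add atoms: none
Why: Organobase-catalysed aminolysis of an unactivated ester (acyl transfer through an acyl-guanidine intermediate), which leaves the non-enolisable β-stereocentre untouched.

Step 4
Reactants: 8 ethyl (2E)-but-2-enoate; 9 (2E)-oct-2-enal
Product: 11 ethyl (4E)-2-ethenyl-3-hydroxydec-4-enoate (mixture of diastereomers), via lithium dienolate 10 (not isolated)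
Conditions: LiN(iPr)2 (1.1 equiv), HMPA, THF, −78 °C; then 9, −78 °C; AcOH
Reagents that add atoms: none
Why: Aldol addition of the extended enolate 10 (γ-deprotonation of the crotonate), which reacts through its α-carbon with the aldehyde carbon of 9 at −78 °C; the two new stereocentres are removed in step 5, so their mixture is of no consequence.

Step 5
Reactants: 11 ethyl (4E)-2-ethenyl-3-hydroxydec-4-enoate
Product: 13 ethyl (2E,4E)-2-ethenyldeca-2,4-dienoate, via acetate 12 (not isolated)
Conditions: Ac2O, Et3N, 4-(dimethylamino)pyridine (cat.), CH2Cl2, 0 °C; then 1,8-diazabicyclo[5.4.0]undec-7-ene (DBU), 0 °C → rt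
Reagents that add atoms: none
Why: Acetylation and E1cB elimination through the doubly activated α-proton; the more stable 2E isomer (ester trans to the dienyl chain) should dominate and is freed from any 2Z isomer by chromatography, because this geometry later fixes C2 of the ring.

Step 6
Reactants: 13 ethyl (2E,4E)-2-ethenyldeca-2,4-dienoate
Product: 14 (2E,4E)-2-ethenyldeca-2,4-dienoic acid
Conditions: LiOH, THF/MeOH/H2O, 0 °C → rt; then 1 M HCl
Reagents that add atoms: lithium hydroxide, [Li+].[OH-]
Why: Saponification of the ester under cold conditions, which should leave the sensitive cross-conjugated triene and its 2E geometry intact.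

Step 7
Reactants: 14 (2E,4E)-2-ethenyldeca-2,4-dienoic acid; 7 (3S,4E)-N-(2-methylpropyl)-3-pentylhex-4-enamide
Product: 17 (2E,4E)-2-ethenyl-N-(2-methylpropyl)-N-[(3S,4E)-3-pentylhex-4-enoyl]deca-2,4-dienamide, via acid chloride 15 (not isolated), via lithium amidate 16 (not isolated)
Conditions: 14, (COCl)2, DMF (cat.), CH2Cl2, 0 °C, evaporate; 7, LiN(SiMe3)2 (1.05 equiv), THF, −78 °C; then 15, −78 → 0 °C
Reagents that add atoms: none
Why: N-Acylation of the lithium amidate 16 by the acid chloride 15, which has no α-hydrogen and cannot form a ketene (imide formation); no stereocentre is formed or touched.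

Step 8
Reactants: 17 (2E,4E)-2-ethenyl-N-(2-methylpropyl)-N-[(3S,4E)-3-pentylhex-4-enoyl]deca-2,4-dienamide
Product: 18 (3E,4Z,6S)-1-(2-methylpropyl)-3-[(2E)-oct-2-en-1-ylidene]-6-pentyl-6,7-dihydroazocine-2,8(1H,3H)-dione
Conditions: second-generation Grubbs catalyst RuCl2(=CHPh)(H2IMes)(PCy3) (10 mol %), CH2Cl2 (1 mM), 40 °C
Reagents that add atoms: none
Why: Ring-closing metathesis of the vinyl and propenyl groups with loss of propene; the eight-membered ring can hold only a Z alkene, the trisubstituted exocyclic and the internal E alkenes are far less reactive, and the pentyl-bearing stereocentre is not involved.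

Step 9
Reactants: 18 (3E,4Z,6S)-1-(2-methylpropyl)-3-[(2E)-oct-2-en-1-ylidene]-6-pentyl-6,7-dihydroazocine-2,8(1H,3H)-dione
Product: 21 (1R,5S,8R,9R)-9-[(1E)-hept-1-en-1-yl]-3-(2-methylpropyl)-8-pentyl-3-azabicyclo[3.3.1]non-6-ene-2,4-dione, via potassium enolate 19 (not isolated), via bridgehead potassium enolate 20 (not isolated)
Conditions: KN(SiMe3)2 (0.2 equiv), THF, −78 → 0 °C; aq. NH4Cl
Reagents that add atoms: none
Why: Substoichiometric KN(SiMe3)2 deprotonates the ring CH2 α to the imide carbonyl of 18 (future C1), the enolate 19 attacks across the ring the exocyclic β-carbon of the alkylidene imide (future C2), and the bridgehead enolate 20 is protonated by a further molecule of 18, which carries the chain. This is a transannular Michael addition, a known reaction type of medium and large rings; bridgehead enolates of bicyclo[3.3.1]nonanones are accessible, and release of eight-membered ring strain should drive the step. The single new C1–C2 bond closes the cyclohexene and the glutarimide rings at once, each in a 6-endo-trig mode because the acceptor C2=C3 bond lies in both new rings. C2 is fixed by the E geometry of the alkylidene: the enolate can reach C2 only perpendicular to the alkylidene plane from inside the ring, so the heptenyl group, which is cis to the ring alkene carbon (future C4), must end over the cyclohexene, trans to both carbonyls. C1 and C3 become bridgeheads and are necessarily cis (one-nitrogen bridge), and their sense relative to C6 follows from the pentyl group taking the equatorial (endo) site, since the alternative places pentyl 1,3-diaxial to the heptenyl group; the addition is reversible, so this is also the thermodynamic outcome. The step needs 1,4- rather than 1,6-addition (six- against eight-membered ring) and retention of the alkylidene geometry, both secured by the ring and by a non-nucleophilic base.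

Step 10
Reactants: 21 (1R,5S,8R,9R)-9-[(1E)-hept-1-en-1-yl]-3-(2-methylpropyl)-8-pentyl-3-azabicyclo[3.3.1]non-6-ene-2,4-dione; 6 2-methylpropan-1-amine
Product: 22 (1R,2R,3S,6R)-2-[(1E)-hept-1-en-1-yl]-N1,N3-bis(2-methylpropyl)-6-pentylcyclohex-4-ene-1,3-dicarboxamide
Conditions: 6 (neat, excess), 2-hydroxypyridine (0.2 equiv), 60 °C
Reagents that add atoms: none
Why: Aminolysis (nucleophilic ring opening) of the bridged imide with 2-hydroxypyridine as proton shuttle; attack at either carbonyl gives the same bis-amide and none of the four stereocentres is involved.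

**Compound list**

1 | (3E)-non-3-en-2-one | CC(=O)/C=C/CCCCC | starting material
2 | (2S,3E)-non-3-en-2-ol | C[C@H](O)/C=C/CCCCC | intermediate
3 | triethyl orthoacetate | CC(OCC)(OCC)OCC | starting material
4 | 1-ethoxy-1-{[(2S,3E)-non-3-en-2-yl]oxy}ethene (mixed ketene acetal) | C=C(OCC)O[C@@H](C)/C=C/CCCCC | intermediate
5 | ethyl (3S,4E)-3-pentylhex-4-enoate | CCOC(=O)C[C@H](CCCCC)/C=C/C | intermediate
6 | 2-methylpropan-1-amine (isobutylamine) | CC(C)CN | starting material
7 | (3S,4E)-N-(2-methylpropyl)-3-pentylhex-4-enamide | CC(C)CNC(=O)C[C@H](CCCCC)/C=C/C | intermediate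
8 | ethyl (2E)-but-2-enoate | C/C=C/C(=O)OCC | starting material
9 | (2E)-oct-2-enal | CCCCC/C=C/C=O | starting material
10 | lithium 1-ethoxybuta-1,3-dien-1-olate (dienolate of 8) | [Li]OC(OCC)=CC=C | intermediate
11 | ethyl (4E)-2-ethenyl-3-hydroxydec-4-enoate (diastereomer mixture) | CCOC(=O)C(C=C)C(O)/C=C/CCCCC | intermediate
12 | ethyl (4E)-3-acetoxy-2-ethenyldec-4-enoate | CCOC(=O)C(C=C)C(OC(C)=O)/C=C/CCCCC | intermediate
13 | ethyl (2E,4E)-2-ethenyldeca-2,4-dienoate | CCOC(=O)/C(C=C)=C/C=C/CCCCC | intermediate
14 | (2E,4E)-2-ethenyldeca-2,4-dienoic acid | OC(=O)/C(C=C)=C/C=C/CCCCC | intermediate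
15 | (2E,4E)-2-ethenyldeca-2,4-dienoyl chloride | ClC(=O)/C(C=C)=C/C=C/CCCCC | intermediate
16 | lithium amidate of 7 | CC(C)CN([Li])C(=O)C[C@H](CCCCC)/C=C/C | intermediate
17 | (2E,4E)-2-ethenyl-N-(2-methylpropyl)-N-[(3S,4E)-3-pentylhex-4-enoyl]deca-2,4-dienamide | CCCCC/C=C/C=C(\C=C)C(=O)N(CC(C)C)C(=O)C[C@H](CCCCC)/C=C/C | intermediate
18 | (3E,4Z,6S)-1-(2-methylpropyl)-3-[(2E)-oct-2-en-1-ylidene]-6-pentyl-6,7-dihydroazocine-2,8(1H,3H)-dione | CCCCC/C=C/C=C1\C=C/[C@@H](CCCCC)CC(=O)N(CC(C)C)C1=O | intermediate
19 | potassium enolate of 18 (deprotonated at the ring CH2) | CCCCC/C=C/C=C1\C=C/[C@@H](CCCCC)C=C([O-])N(CC(C)C)C1=O.[K+] | intermediate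
20 | bridgehead potassium enolate of 21 | CCCCC/C=C/[C@H]1[C@H]2[C@H](CCCCC)C=CC1=C([O-])N(CC(C)C)C2=O.[K+] | intermediate
21 | (1R,5S,8R,9R)-9-[(1E)-hept-1-en-1-yl]-3-(2-methylpropyl)-8-pentyl-3-azabicyclo[3.3.1]non-6-ene-2,4-dione | CCCCC/C=C/[C@H]1[C@H]2[C@H](CCCCC)C=C[C@@H]1C(=O)N(CC(C)C)C2=O | intermediate
22 | (1R,2R,3S,6R)-2-[(1E)-hept-1-en-1-yl]-N1,N3-bis(2-methylpropyl)-6-pentylcyclohex-4-ene-1,3-dicarboxamide | CCCCC/C=C/[C@H]1[C@H](C(=O)NCC(C)C)[C@H](CCCCC)C=C[C@@H]1C(=O)NCC(C)C | target

**Totals.** Total step count: 10. Longest linear sequence: 7 steps (steps 4–10, or equally steps 1–3 and 7–10).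

**Steps most likely to fail**

1. Step 9 (key step). The pyramidal bridgehead enolate may form too reluctantly, so that the open enolate simply persists. The base may also scramble the exocyclic alkene geometry, which would erode the configuration at C2. Fallback, setting out from 18: the bond is made in a neutral radical manifold that needs no bridgehead enolate. Soft enolisation (TBSOTf, Et3N) should give the silyl ketene N,O-acetal F1, and NBS should convert it into the α-bromo imide F2. Bu3SnH with Et3B/air at room temperature should then generate the α-imidoyl radical, which adds across the ring to the same exocyclic carbon, again perpendicular to the alkylidene plane, so the stereochemical argument is unchanged. Hydrogen transfer to the bridgehead radical comes back to the route at 21.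

2. Step 8. Intermolecular metathesis (oligomerisation) may outcompete closure of the strained eight-membered ring, or the conjugated diene may arrest the catalyst.

3. Step 10. Ring opening of the hindered, N-alkylated bridged imide may stall, or forcing conditions may cause epimerisation α to the carbonyls. Fallback, setting out from 21: the imide is opened in two stages. LiOH in aqueous THF at 0 °C should give the amide acid F3 together with the regioisomeric amide acid F4, and both are coupled with 6 (EDC·HCl, HOBt, CH2Cl2) to converge on 22.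

**Further compounds**

F1 | step 9 | tert-butyldimethylsilyl ketene N,O-acetal of 18 | CCCCC/C=C/C=C1\C=C/[C@@H](CCCCC)C=C(O[Si](C)(C)C(C)(C)C)N(CC(C)C)C1=O
F2 | step 9 | 7-bromo derivative of 18 (α-bromo imide, epimer mixture) | CCCCC/C=C/C=C1\C=C/[C@@H](CCCCC)C(Br)C(=O)N(CC(C)C)C1=O
F3 | step 10 | (1R,2R,3S,6R)-2-[(1E)-hept-1-en-1-yl]-3-[(2-methylpropyl)carbamoyl]-6-pentylcyclohex-4-ene-1-carboxylic acid | CCCCC/C=C/[C@H]1[C@H](C(=O)O)[C@H](CCCCC)C=C[C@@H]1C(=O)NCC(C)C
F4 | step 10 | (1S,4R,5R,6S)-6-[(1E)-hept-1-en-1-yl]-5-[(2-methylpropyl)carbamoyl]-4-pentylcyclohex-2-ene-1-carboxylic acid | CCCCC/C=C/[C@H]1[C@H](C(=O)NCC(C)C)[C@H](CCCCC)C=C[C@@H]1C(=O)O
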